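**Strategy.** The cyclohexane ring (ionone numbering: C1 gem-dimethyl, C3 acyloxy, C5/C6 epoxide carbons) is disconnected at C1–C2 and C3–C4. Everything rests on a catalytic enantioselective Diels–Alder reaction between a 2-silyloxy diene (C4=C5–C6=C1, the silyl dienol ether of isopropyl isopropenyl ketone) and methyl vinyl ketone (C2=C3). It exploits the fact that the epoxide, a masked C5=C6 alkene, lies where a [4+2] leaves its double bond, para to oxygenated C3. One operation closes the ring, creates the quaternary C1, sets the C3 configuration and delivers C5=C6 as a regiodefined enol ether for side-chain coupling. The acetyl group at C3 is later exchanged for oxygen by Baeyer–Villiger oxidation; directed epoxidation and an inverting esterification finish the synthesis.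

Key step: step 3

Assumption: the (S)-configured oxazaborolidinium catalyst is taken to give the (1S)-adduct 6 (enone bound s-trans, acetyl endo); should the sense of induction be opposite for this diene, the (R)-catalyst is used and nothing else changes.

Atom numbering used below (ionone convention): ring C1 (gem-dimethyl), C2, C3 (oxygenated), C4, C5 (methyl-bearing), C6 (side-chain-bearing); side chain C7=C8–C9(=O)–C10.

Step 1
Reactants: 1 N-methoxy-N-methylisobutyramide; 2 isopropenylmagnesium bromide
Product: 3 2,4-dimethylpent-1-en-3-one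
Conditions: THF, 0 °C → rt; inverse quench into cold 1 M HCl
Reagents that add atoms: none
Why: Weinreb ketone synthesis: the alkenyl Grignard reagent adds once to the N-methoxy-N-methyl amide because the magnesium-chelated tetrahedral adduct survives until the acidic quench, which also keeps the liberated hydroxylamine from adding to the new enone.

Step 2
Reactants: 3 2,4-dimethylpent-1-en-3-one
Product: 4 tert-butyl[(2,4-dimethylpenta-1,3-dien-3-yl)oxy]dimethylsilane
Conditions: TBSOTf, Et3N, CH2Cl2, 0 °C → rt
Reagents that add atoms: tert-butyldimethylsilyl trifluoromethanesulfonate (TBSOTf), CC(C)(C)[Si](C)(C)OS(=O)(=O)C(F)(F)F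
Why: Soft enolisation to a silyl dienol ether: the silyl triflate activates the carbonyl and triethylamine removes the only enolisable hydrogen (the isopropyl methine), so the cross-conjugated 2-silyloxy diene forms as a single regioisomer without stereochemical issue.

Step 3
Reactants: 4 tert-butyl[(2,4-dimethylpenta-1,3-dien-3-yl)oxy]dimethylsilane; 5 methyl vinyl ketone
Product: 6 1-[(1S)-4-(tert-butyldimethylsilyloxy)-3,5,5-trimethylcyclohex-3-en-1-yl]ethan-1-one
Conditions: (S)-1-(2-methylphenyl)-3,3-diphenyltetrahydro-1H,3H-pyrrolo[1,2-c][1,3,2]oxazaborole (20 mol%) activated by HN(SO2CF3)2 (18 mol%), CH2Cl2, −78 → −40 °C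
Reagents that add atoms: none
Why: The N-protonated oxazaborolidinium ion binds the carbonyl oxygen of 5 and lowers its LUMO; the electron-rich tetrasubstituted terminus of the silyl enol ether of 4 (C1) attacks the β-CH2 (C2) in a highly asynchronous, Mukaiyama–Michael-like transition state and the developing boron enolate carbon (C3) closes onto the isopropenyl CH2 (C4), so C1–C2 and C3–C4 arise in one Diels–Alder event. The closest known reaction type is the oxazaborolidinium-catalysed enantioselective Diels–Alder reaction of 2-silyloxy-1,3-dienes with enones and acrylates, together with strong-Lewis-acid Diels–Alder reactions of hindered silyloxy dienes that build quaternary carbons. The cyclohexene ring closes by intermolecular [4+2] cycloaddition (in the stepwise limit a 6-endo-trig Michael closure onto the silyloxy-activated enone), leaving C5=C6 as a regiodefined silyl enol ether. The single new stereocentre C3 is controlled by the catalyst, which shields one face of the bound enone while the acetyl group adopts the endo orientation. The step needs "para" regioselectivity (acetyl at C3, not next to the gem-dimethyl carbon); this is secured by the 2-silyloxy group, which makes C1 the nucleophilic terminus and stabilises oxocarbenium character at C6, while the unhindered CH2 of 5 tolerates formation of the quaternary C1.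

Step 4
Reactants: 6 1-[(1S)-4-(tert-butyldimethylsilyloxy)-3,5,5-trimethylcyclohex-3-en-1-yl]ethan-1-one
Product: 7 (4S)-4-acetyl-2,6,6-trimethylcyclohex-1-en-1-yl trifluoromethanesulfonate
Conditions: CsF, PhN(SO2CF3)2, 1,2-dimethoxyethane, rt
Reagents that add atoms: N-phenylbis(trifluoromethanesulfonimide), O=S(=O)(N(c1ccccc1)S(=O)(=O)C(F)(F)F)C(F)(F)F
Why: Fluoride-mediated silyl enol ether to enol triflate exchange: fluoride cleaves the O–Si bond and the regiodefined tetrasubstituted enolate is trapped on oxygen in situ by the triflimide, so the C5=C6 position fixed by the cycloaddition is kept while the low steady-state basicity should spare the acetyl-bearing stereocentre.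

Step 5
Reactants: 7 (4S)-4-acetyl-2,6,6-trimethylcyclohex-1-en-1-yl trifluoromethanesulfonate
Product: 9 (4S)-4-hydroxy-2,6,6-trimethylcyclohex-1-en-1-yl trifluoromethanesulfonate, via acetate ester 8 (not isolated)
Conditions: mCPBA, CH2Cl2, 0 °C → rt; aqueous Na2SO3/NaHCO3 wash; then K2CO3 (cat.), MeOH, 0 °C
Reagents that add atoms: meta-chloroperbenzoic acid (mCPBA), O=C(OO)c1cccc(Cl)c1
Why: Baeyer–Villiger oxidation followed by transesterification: the secondary ring carbon migrates in preference to methyl with retention of configuration, the electron-poor enol triflate is inert to the peracid, and mild methanolysis of the resulting acetate frees the (S)-alcohol.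

Step 6
Reactants: 9 (4S)-4-hydroxy-2,6,6-trimethylcyclohex-1-en-1-yl trifluoromethanesulfonate; 5 methyl vinyl ketone
Product: 10 (3E)-4-[(4S)-4-hydroxy-2,6,6-trimethylcyclohex-1-en-1-yl]but-3-en-2-one [(S)-3-hydroxy-β-ionone]
Conditions: Pd(OAc)2 (5 mol%), PPh3 (10 mol%), Et3N, DMF, 70 °C
Reagents that add atoms: none
Why: Heck reaction: oxidative addition of the enol triflate to zerovalent palladium, insertion of the vinyl ketone at its unsubstituted terminus and syn β-hydride elimination give the (E)-dienone; the C3 stereocentre is remote and untouched.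

Step 7
Reactants: 10 (S)-3-hydroxy-β-ionone
Product: 11 (3E)-4-[(1S,4R,6R)-4-hydroxy-2,2,6-trimethyl-7-oxabicyclo[4.1.0]heptan-1-yl]but-3-en-2-one [(3R,5R,6S) syn-epoxy alcohol]
Conditions: VO(acac)2 (cat.), t-BuOOH, toluene, 0 °C → rt
Reagents that add atoms: tert-butyl hydroperoxide, CC(C)(C)OO
Why: Hydroxyl-directed vanadium-catalysed epoxidation: the homoallylic C3 alkoxide binds vanadium and the coordinated tert-butyl peroxide is delivered intramolecularly to the face of the electron-rich tetrasubstituted C5=C6 bond syn to the hydroxyl, setting C5 (R) and C6 (S), while the electron-poor C7=C8 enone bond does not react.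

Step 8
Reactants: 11 (3R,5R,6S) syn-epoxy alcohol; 12 tetradecanoic acid
Product: 13 (3E)-4-[(1S,4S,6R)-2,2,6-trimethyl-4-(tetradecanoyloxy)-7-oxabicyclo[4.1.0]heptan-1-yl]but-3-en-2-one (target)
Conditions: PPh3, DIAD, toluene, 0 °C → rt
Reagents that add atoms: none
Why: Mitsunobu esterification: the tetradecanoate ion displaces the alkoxyphosphonium group in an SN2 reaction with inversion at C3 (R to S), which turns the syn epoxy alcohol into the anti epoxy ester of the target under neutral conditions that spare epoxide and enone.

**Compound list**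

1 | N-methoxy-N-methylisobutyramide | CC(C)C(=O)N(C)OC | starting material
2 | isopropenylmagnesium bromide | CC(=C)[Mg]Br | starting material
3 | 2,4-dimethylpent-1-en-3-one | CC(C)C(=O)C(C)=C | intermediate
4 | tert-butyl[(2,4-dimethylpenta-1,3-dien-3-yl)oxy]dimethylsilane | CC(C)=C(O[Si](C)(C)C(C)(C)C)C(C)=C | intermediate
5 | methyl vinyl ketone (but-3-en-2-one) | CC(=O)C=C | starting material
6 | 1-[(1S)-4-(tert-butyldimethylsilyloxy)-3,5,5-trimethylcyclohex-3-en-1-yl]ethan-1-one | CC(=O)[C@@H]1CC(C)(C)C(O[Si](C)(C)C(C)(C)C)=C(C)C1 | intermediate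
7 | (4S)-4-acetyl-2,6,6-trimethylcyclohex-1-en-1-yl trifluoromethanesulfonate | CC(=O)[C@@H]1CC(C)(C)C(OS(=O)(=O)C(F)(F)F)=C(C)C1 | intermediate
8 | (4S)-4-acetoxy-2,6,6-trimethylcyclohex-1-en-1-yl trifluoromethanesulfonate (acetate ester) | CC(=O)O[C@@H]1CC(C)(C)C(OS(=O)(=O)C(F)(F)F)=C(C)C1 | intermediate
9 | (4S)-4-hydroxy-2,6,6-trimethylcyclohex-1-en-1-yl trifluoromethanesulfonate | O[C@@H]1CC(C)(C)C(OS(=O)(=O)C(F)(F)F)=C(C)C1 | intermediate
10 | (3E)-4-[(4S)-4-hydroxy-2,6,6-trimethylcyclohex-1-en-1-yl]but-3-en-2-one, (S)-3-hydroxy-β-ionone | O[C@@H]1CC(C)(C)C(/C=C/C(C)=O)=C(C)C1 | intermediate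
11 | (3E)-4-[(1S,4R,6R)-4-hydroxy-2,2,6-trimethyl-7-oxabicyclo[4.1.0]heptan-1-yl]but-3-en-2-one, (3R,5R,6S) syn-epoxy alcohol | O[C@@H]1CC(C)(C)[C@]2(/C=C/C(C)=O)O[C@]2(C)C1 | intermediate
12 | tetradecanoic (myristic) acid | CCCCCCCCCCCCCC(=O)O | starting material
13 | (3E)-4-[(1S,4S,6R)-2,2,6-trimethyl-4-(tetradecanoyloxy)-7-oxabicyclo[4.1.0]heptan-1-yl]but-3-en-2-one, (3S,5R,6S) | CCCCCCCCCCCCCC(=O)O[C@H]1CC(C)(C)[C@]2(/C=C/C(C)=O)O[C@]2(C)C1 | target

**Totals.** Total step count: 8. Longest linear sequence: 8 steps (1 → 3 → 4 → 6 → 7 → 9 → 10 → 11 → 13).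

**Steps most likely to fail and fallbacks**

Step 3 (key cycloaddition), loss of catalyst control. The tetrasubstituted diene may react through a fully stepwise Michael/ring-closure pathway in which the catalyst no longer differentiates the faces when C3–C4 forms. The acidic catalyst may also protodesilylate the diene. Either would give low enantiomeric purity or poor conversion. The fallback replaces asymmetric catalysis by resolution and sets out from 4 and 5. The cycloaddition is run with an achiral strong Lewis acid (AlBr3/AlMe3 in toluene/CH2Cl2) to give racemic 1-[4-(tert-butyldimethylsilyloxy)-3,5,5-trimethylcyclohex-3-en-1-yl]ethan-1-one F1. The conditions of steps 4 to 6 then carry it through racemic 4-acetyl-2,6,6-trimethylcyclohex-1-en-1-yl trifluoromethanesulfonate F2, racemic 4-acetoxy-2,6,6-trimethylcyclohex-1-en-1-yl trifluoromethanesulfonate F3 (not isolated) and racemic 4-hydroxy-2,6,6-trimethylcyclohex-1-en-1-yl trifluoromethanesulfonate F4 to racemic 3-hydroxy-β-ionone F5. Lipase-catalysed transesterification (Burkholderia cepacia lipase, vinyl acetate, tert-butyl methyl ether, rt) is expected, by the empirical size rule with the gem-dimethyl flank as the large group, to acetylate the (3R)-alcohol to (R)-3-acetoxy-β-ionone F6. The unreacted (S)-alcohol is compound 10, where the route is re-joined.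

Step 4 (enol triflate formation), proton transfer. The fluoride-generated enolate can be quenched by, or equilibrate with, the enolisable methyl ketone. This would give desilylated diketone, triflation of the wrong enolate or epimerisation of the acetyl-bearing carbon. The fallback forms the enolate by deprotonation only after the methyl ketone has been removed, and sets out from 6. HF·pyridine in THF hydrolyses the silyl enol ether to (4S)-4-acetyl-2,2,6-trimethylcyclohexan-1-one F7 (C6 epimers, inconsequential). mCPBA should oxidise the unhindered methyl ketone in preference to the 2,2,6-trisubstituted ring ketone, giving (1S)-3,3,5-trimethyl-4-oxocyclohexyl acetate F8. K2CO3/MeOH gives (4S)-4-hydroxy-2,2,6-trimethylcyclohexan-1-one F9. LDA (2.2 equiv, THF, −78 °C) then forms the alkoxide–enolate, whose only possible enolate is trapped on oxygen by PhN(SO2CF3)2 to give compound 9, where the route is re-joined.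

Step 8 (inverting esterification), elimination or epoxide damage. Displacement at the ring carbinol flanked by the gem-dimethyl group may be slow. E2 elimination of the alkoxyphosphonium ion or opening of the acid-labile tetrasubstituted epoxide could then compete.

**Further compounds**

F1 | step 3 | racemic 1-[4-(tert-butyldimethylsilyloxy)-3,5,5-trimethylcyclohex-3-en-1-yl]ethan-1-one | CC(=O)C1CC(C)(C)C(O[Si](C)(C)C(C)(C)C)=C(C)C1
F2 | step 3 | racemic 4-acetyl-2,6,6-trimethylcyclohex-1-en-1-yl trifluoromethanesulfonate | CC(=O)C1CC(C)(C)C(OS(=O)(=O)C(F)(F)F)=C(C)C1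
F3 | step 3 | racemic 4-acetoxy-2,6,6-trimethylcyclohex-1-en-1-yl trifluoromethanesulfonate | CC(=O)OC1CC(C)(C)C(OS(=O)(=O)C(F)(F)F)=C(C)C1
F4 | step 3 | racemic 4-hydroxy-2,6,6-trimethylcyclohex-1-en-1-yl trifluoromethanesulfonate | OC1CC(C)(C)C(OS(=O)(=O)C(F)(F)F)=C(C)C1
F5 | step 3 | racemic 3-hydroxy-β-ionone | OC1CC(C)(C)C(/C=C/C(C)=O)=C(C)C1
F6 | step 3 | (R)-3-acetoxy-β-ionone | CC(=O)O[C@H]1CC(C)(C)C(/C=C/C(C)=O)=C(C)C1
F7 | step 4 | (4S)-4-acetyl-2,2,6-trimethylcyclohexan-1-one | CC(=O)[C@@H]1CC(C)(C)C(=O)C(C)C1
F8 | step 4 | (1S)-3,3,5-trimethyl-4-oxocyclohexyl acetate | CC(=O)O[C@@H]1CC(C)(C)C(=O)C(C)C1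
F9 | step 4 | (4S)-4-hydroxy-2,2,6-trimethylcyclohexan-1-one | O[C@@H]1CC(C)(C)C(=O)C(C)C1
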